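## Retrosynthetic overview

- **Feature:** in ring A of tangeretin the fusion carbons C4a and C8a are neighbours, and the other four carbons (C5, C6, C7, C8) each carry OMe. Cutting C4–C4a and O1–C8a therefore leaves 3,4,5,6-tetramethoxybenzyne. Its two aryne carbons are exchanged by a mirror plane, so the orientation of addition does not matter.
- **Partner:** a third cut at O1–C2 shows that O1, C2, C3, C4 (with its carbonyl oxygen) and ring B all come from 3-(4-methoxyphenyl)propiolic acid 14.
- **Aryne source:** the ortho-silylaryl triflate 13 comes from bromophenol 8 by O-silylation, retro-Brook shift and triflation. Compound 8 comes from phenol 7, made from 1,2,3,4-tetramethoxybenzene 4 by ortho-lithiation, borylation and oxidation. Compound 4 comes from 2,3,4-trimethoxybenzaldehyde 1.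
- **Ring order:** rings A and B are bought in. Ring C is the only ring formed, and it closes in the last step.

Key step: step 7

Assumption: tangeretin has no stereocentre and no stereogenic double bond, so no stereocontrol is needed; flavone numbering (O1, C2, C3, C4, C4a, C5 to C8, C8a) is used for the target atoms.

## Route

Step 1
Reactants: 1 2,3,4-trimethoxybenzaldehyde
Product: 3 2,3,4-trimethoxyphenol, via aryl formate 2 (not isolated)
Conditions: 30% aq H2O2, cat. H2SO4, MeOH, rt
Reagents that add atoms: hydrogen peroxide, OO
Why: Acid-catalysed Dakin-type (Baeyer–Villiger) oxidation, in which the ortho and para methoxy groups make the aryl group migrate in preference to hydride, and formate 2 is methanolysed in the same flask.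

Step 2
Reactants: 3 2,3,4-trimethoxyphenol
Product: 4 1,2,3,4-tetramethoxybenzene
Conditions: MeI, K2CO3, acetone, reflux
Reagents that add atoms: iodomethane, CI
Why: Williamson ether synthesis (SN2 O-methylation of the potassium phenoxide), and 3 has no other nucleophilic site.

Step 3
Reactants: 4 1,2,3,4-tetramethoxybenzene
Product: 7 2,3,4,5-tetramethoxyphenol, via aryllithium 5 (not isolated), via dimethyl arylboronate 6 (not isolated)
Conditions: n-BuLi, TMEDA, THF, 0 °C; B(OMe)3, −78 °C to rt; AcOH, 30% aq H2O2, 0 °C to rt
Reagents that add atoms: hydrogen peroxide, OO (phenol oxygen of 7); n-butyllithium, [Li]CCCC (lithium of 5 only); trimethyl borate, COB(OC)OC (boron group of 6 only)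
Why: Directed ortho-metalation, borylation and oxidative boron-to-oxygen aryl shift, in which the two ring hydrogens of 4 are equivalent and each lies ortho to a methoxy group so only one aryllithium can form, and the weakly acidic peroxide medium spares the oxidation-prone phenol.

Step 4
Reactants: 7 2,3,4,5-tetramethoxyphenol
Product: 8 2-bromo-3,4,5,6-tetramethoxyphenol
Conditions: NBS, dry MeCN, −20 to 0 °C, dark
Reagents that add atoms: N-bromosuccinimide, O=C1CCC(=O)N1Br
Why: Electrophilic aromatic bromination at the only unsubstituted ring carbon, which is ortho to the free hydroxyl, while the dry cold medium withholds the water that oxidation to a methoxyquinone would need.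

Step 5
Reactants: 8 2-bromo-3,4,5,6-tetramethoxyphenol
Product: 9 (2-bromo-3,4,5,6-tetramethoxyphenoxy)trimethylsilane
Conditions: HMDS, THF, 70 °C; volatiles removed in vacuo
Reagents that add atoms: hexamethyldisilazane, C[Si](C)(C)N[Si](C)(C)C
Why: O-silylation of a phenol with a disilazane, driven by loss of ammonia, gives a salt-free silyl ether that is usable after evaporation.

Step 6
Reactants: 9 (2-bromo-3,4,5,6-tetramethoxyphenoxy)trimethylsilane; 10 trifluoromethanesulfonic anhydride
Product: 13 2,3,4,5-tetramethoxy-6-(trimethylsilyl)phenyl trifluoromethanesulfonate, via aryllithium 11 (not isolated), via lithium phenoxide 12 (not isolated)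
Conditions: n-BuLi, THF, −78 °C; then Tf2O, −78 to 0 °C
Reagents that add atoms: trifluoromethanesulfonic anhydride 10, O=S(=O)(OS(=O)(=O)C(F)(F)F)C(F)(F)F; n-butyllithium, [Li]CCCC (lithium of 11 and 12 only)
Why: Bromine–lithium exchange outruns attack at silicon, aryllithium 11 undergoes the 1,3 oxygen-to-carbon silyl shift (retro-Brook rearrangement) driven by formation of phenoxide 12, and O-sulfonylation by 10 traps it, which is the standard entry to ortho-silylaryl triflates.

Step 7
Reactants: 13 2,3,4,5-tetramethoxy-6-(trimethylsilyl)phenyl trifluoromethanesulfonate; 14 3-(4-methoxyphenyl)propiolic acid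
Product: 19 tangeretin (5,6,7,8,4'-pentamethoxyflavone), via caesium carboxylate 15 (not isolated), via tetramethoxybenzyne 16 (not isolated), via aryl anion 17 (not isolated), via ynone phenoxide 18 (not isolated)
Conditions: CsF (4 equiv), dry THF, 125 °C, sealed tube
Reagents that add atoms: caesium fluoride, [F-].[Cs+] (caesium ion of 15, 17 and 18 only; no atom of it stays in 19)
Why: Fluoride attacks the silicon of 13 and triflate departs, releasing aryne 16 slowly because CsF is sparingly soluble in THF; carboxylate 15 adds through oxygen to one aryne carbon (O1–C8a), the carbanion of 17 attacks the neighbouring ester carbonyl through a strained four-centre tetrahedral arrangement that opens to the ortho-acylphenoxide 18 (C4–C4a), and the phenoxide adds to the alkyne carbon bearing the anisyl group (O1–C2), after which C3 takes back the acid proton that was stored as bifluoride. The closest known reaction type is the insertion of arynes into the acyl–oxygen bond of carboxylic acids, which gives ortho-hydroxyaryl ketones and, with arylpropiolic acids, carries on to flavones. Ring C, the only ring formed, closes by a 6-endo-dig oxa-Michael addition, and no stereocentre is created. No regioselectivity is needed, because a mirror plane through the midpoints of the aryne bond and of C6–C7 exchanges the two aryne carbons, each flanked by one methoxy group, so both orientations lead to 19. Acyl transfer has to outrun protonation of 17: the only acidic proton is held as bifluoride by the excess CsF in dry THF, the acyl group sits next to the carbanion, and the high temperature helps the strained intramolecular path. The 6-endo closure has to beat the 5-exo one: attack at the anisyl-bearing carbon gives a carbonyl-stabilised allenolate, whereas 5-exo attack would put a vinyl anion next to the electron-rich anisyl ring, and in an aprotic medium that less stable adduct is not trapped and reverts.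

## Compound list

1 | 2,3,4-trimethoxybenzaldehyde | COc1ccc(C=O)c(OC)c1OC | starting material
2 | 2,3,4-trimethoxyphenyl formate | COc1ccc(OC=O)c(OC)c1OC | intermediate
3 | 2,3,4-trimethoxyphenol | COc1ccc(O)c(OC)c1OC | intermediate
4 | 1,2,3,4-tetramethoxybenzene | COc1ccc(OC)c(OC)c1OC | intermediate
5 | (2,3,4,5-tetramethoxyphenyl)lithium | COc1cc([Li])c(OC)c(OC)c1OC | intermediate
6 | dimethyl (2,3,4,5-tetramethoxyphenyl)boronate | COB(OC)c1cc(OC)c(OC)c(OC)c1OC | intermediate
7 | 2,3,4,5-tetramethoxyphenol | COc1cc(O)c(OC)c(OC)c1OC | intermediate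
8 | 2-bromo-3,4,5,6-tetramethoxyphenol | COc1c(Br)c(O)c(OC)c(OC)c1OC | intermediate
9 | (2-bromo-3,4,5,6-tetramethoxyphenoxy)trimethylsilane | COc1c(Br)c(O[Si](C)(C)C)c(OC)c(OC)c1OC | intermediate
10 | trifluoromethanesulfonic anhydride | O=S(=O)(OS(=O)(=O)C(F)(F)F)C(F)(F)F | starting material
11 | [2,3,4,5-tetramethoxy-6-(trimethylsilyloxy)phenyl]lithium | COc1c([Li])c(O[Si](C)(C)C)c(OC)c(OC)c1OC | intermediate
12 | lithium 2,3,4,5-tetramethoxy-6-(trimethylsilyl)phenoxide | COc1c([Si](C)(C)C)c([O-])c(OC)c(OC)c1OC.[Li+] | intermediate
13 | 2,3,4,5-tetramethoxy-6-(trimethylsilyl)phenyl trifluoromethanesulfonate | COc1c(OC)c(OC)c(OS(=O)(=O)C(F)(F)F)c([Si](C)(C)C)c1OC | intermediate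
14 | 3-(4-methoxyphenyl)propiolic acid | COc1ccc(C#CC(=O)O)cc1 | starting material
15 | caesium 3-(4-methoxyphenyl)propiolate | COc1ccc(C#CC(=O)[O-])cc1.[Cs+] | intermediate
16 | 3,4,5,6-tetramethoxybenzyne | COC1=C(OC)C(OC)=C(OC)C#C1 | intermediate
17 | caesium salt of the C6 carbanion of 2,3,4,5-tetramethoxyphenyl 3-(4-methoxyphenyl)propiolate (carbanion ortho to the ester oxygen) | COc1ccc(C#CC(=O)Oc2[c-]c(OC)c(OC)c(OC)c2OC)cc1.[Cs+] | intermediate
18 | caesium 2,3,4,5-tetramethoxy-6-[3-(4-methoxyphenyl)propioloyl]phenoxide | COc1ccc(C#CC(=O)c2c([O-])c(OC)c(OC)c(OC)c2OC)cc1.[Cs+] | intermediate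
19 | tangeretin, 5,6,7,8-tetramethoxy-2-(4-methoxyphenyl)-4H-chromen-4-one | COc1ccc(-c2cc(=O)c3c(OC)c(OC)c(OC)c(OC)c3o2)cc1 | target

## Step count

- Total step count: 7
- Longest linear sequence: 7 steps (1 to 19)

## Steps most likely to fail

**1. Step 7.**
- The aryl anion may be protonated before the acyl group shifts, which would stop the cascade at simple O-arylation.
- The propiolate may lose CO2 at 125 °C.
- The phenoxide may close in the 5-exo sense, or it may be arylated by a second aryne.
- The fallback sets out from 7 and comes back at 19, building ring C by classical carbonyl chemistry instead of aryne insertion.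
  - Friedel–Crafts C-acetylation of 7 at its only free ring carbon (Ac2O, BF3·OEt2, warm) should give 1-(2-hydroxy-3,4,5,6-tetramethoxyphenyl)ethan-1-one F1.
  - Claisen–Schmidt condensation of F1 with 4-methoxybenzaldehyde (KOH, EtOH, rt) should give (E)-1-(2-hydroxy-3,4,5,6-tetramethoxyphenyl)-3-(4-methoxyphenyl)prop-2-en-1-one F2.
  - Oxidative cyclisation of F2 (cat. I2, DMSO, 130 °C) should then give 19.

**2. Step 4.**
- Oxidative demethylation of the para-methoxyphenol may compete with ring bromination.
- The fallback sets out from 4 and comes back at 8. It replaces steps 3 and 4, so bromine enters a non-phenolic, less oxidisable ring.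
  - Vilsmeier–Haack formylation of 4 (POCl3, DMF, 80 °C) should give 2,3,4,5-tetramethoxybenzaldehyde F3.
  - Bromination at the last free ring carbon (NBS, DMF, rt) should give 2-bromo-3,4,5,6-tetramethoxybenzaldehyde F4.
  - Baeyer–Villiger oxidation (mCPBA, CH2Cl2, rt) should give 2-bromo-3,4,5,6-tetramethoxyphenyl formate F5.
  - Methanolysis of F5 (K2CO3, MeOH, rt) releases 8.

**3. Step 6.**
- The silyl shift may stay incomplete, or n-BuLi may attack the O–Si bond.
- The doubly flanked phenoxide may triflate slowly.
- The very electron-rich arylsilane may lose its silyl group by protodesilylation during work-up.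
- The fallback sets out from 7 and comes back at 13. It replaces steps 4 to 6 and forms the C–Si bond by carbamate-directed metalation instead of rearrangement.
  - Carbamoylation of 7 (Et2NCOCl, NaH, THF) should give 2,3,4,5-tetramethoxyphenyl diethylcarbamate F6.
  - Directed ortho-metalation and silylation (s-BuLi, TMEDA, THF, −78 °C; TMSCl) should give 2,3,4,5-tetramethoxy-6-(trimethylsilyl)phenyl diethylcarbamate F7.
  - Reductive removal of the carbamate (LiAlH4, THF, reflux) should give 2,3,4,5-tetramethoxy-6-(trimethylsilyl)phenol F8.
  - Triflation of the isolated phenol with 10 (pyridine, CH2Cl2, 0 °C) gives 13.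

## Further compounds

F1 | step 7 | 1-(2-hydroxy-3,4,5,6-tetramethoxyphenyl)ethan-1-one | CC(=O)c1c(O)c(OC)c(OC)c(OC)c1OC
F2 | step 7 | (E)-1-(2-hydroxy-3,4,5,6-tetramethoxyphenyl)-3-(4-methoxyphenyl)prop-2-en-1-one | COc1ccc(/C=C/C(=O)c2c(O)c(OC)c(OC)c(OC)c2OC)cc1
F3 | step 4 | 2,3,4,5-tetramethoxybenzaldehyde | COc1cc(C=O)c(OC)c(OC)c1OC
F4 | step 4 | 2-bromo-3,4,5,6-tetramethoxybenzaldehyde | COc1c(Br)c(C=O)c(OC)c(OC)c1OC
F5 | step 4 | 2-bromo-3,4,5,6-tetramethoxyphenyl formate | COc1c(Br)c(OC=O)c(OC)c(OC)c1OC
F6 | step 6 | 2,3,4,5-tetramethoxyphenyl diethylcarbamate | CCN(CC)C(=O)Oc1cc(OC)c(OC)c(OC)c1OC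
F7 | step 6 | 2,3,4,5-tetramethoxy-6-(trimethylsilyl)phenyl diethylcarbamate | CCN(CC)C(=O)Oc1c([Si](C)(C)C)c(OC)c(OC)c(OC)c1OC
F8 | step 6 | 2,3,4,5-tetramethoxy-6-(trimethylsilyl)phenol | COc1c([Si](C)(C)C)c(O)c(OC)c(OC)c1OC
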